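**Retrosynthetic overview**
1. Rings: A/C = chromanone, B = pendant arene, D = dimethylpyran fused to B. Primed chromane numbers (O1', C2', C3', C4', C4a', C8', C8a') refer to B/D, unprimed numbers to A/C.
2. Disconnection 1 (after removal of two benzyl ethers): the C3'–C4' bond between the two carbinol carbons. It is made by an enantioselective, trans-selective reductive (pinacol) cyclisation of a dialdehyde, which gives ring D, both hydroxyl groups and both D-ring stereocentres in one operation.
3. Enabling feature: the trans-3',4'-diol is a pinacol retron whose carbons are joined 1,6 through C4a'–C8a'–O1'–C2'. C4' is a formyl carbon conjugated to ring B, the only carbonyl that trivalent titanium reduces. C3' is a formyl carbon on the quaternary gem-dimethyl C2', so it has no enolisable hydrogen and gains Thorpe–Ingold help.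
4. Disconnection 2: C2–C6' by rhodium-catalysed asymmetric 1,4-addition of a ring B boronic acid to 7-(benzyloxy)chromone, which sets C2. The two formyl groups travel as CH2OH groups.
5. Ring order: A, B and the unsaturated ring C come with the starting materials. Ring C becomes the saturated chiral pyranone in step 6, and ring D is closed in step 8.

Key step: step 8

Assumption: the sense of induction in step 6 is assigned by analogy ((S)-biaryl diphosphines give (S)-3-arylcyclohexanones, which maps onto (2S)-flavanones), and if a trial run shows the opposite sense, the equally available antipodal ligand is used. For step 8, both salen antipodes are equally available, and the one that delivers 11 is fixed in a trial run.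

**Route**

Step 1
Reactants: 1 5-bromo-2,3-dihydroxybenzaldehyde
Product: 2 3-(benzyloxy)-5-bromo-2-hydroxybenzaldehyde
Conditions: NaH (2.2 equiv), DMSO, 20 °C; BnBr (1.0 equiv); aq. HCl
Reagents that add atoms: benzyl bromide, BrCc1ccccc1
Why: Williamson etherification of the dianion, in which the 2-phenoxide is delocalised into and chelated by the ortho formyl group, so the more basic 3-phenoxide should take up the single equivalent of benzyl bromide; no stereocentre is formed.

Step 2
Reactants: 2 3-(benzyloxy)-5-bromo-2-hydroxybenzaldehyde; 3 ethyl 2-bromo-2-methylpropanoate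
Product: 4 ethyl 2-[2-(benzyloxy)-4-bromo-6-formylphenoxy]-2-methylpropanoate
Conditions: Cs2CO3, DMF, 60 °C, bromide added in portions
Reagents that add atoms: none
Why: Williamson-type SN2 alkylation of a 2,6-disubstituted phenoxide by a tertiary alpha-bromo ester, the reaction type used for hindered fibrate-type aryloxyisobutyrates, helped by the activating ester and the weakly basic caesium phenoxide; the product has no enolisable hydrogen that could attack the formyl group.

Step 3
Reactants: 4 ethyl 2-[2-(benzyloxy)-4-bromo-6-formylphenoxy]-2-methylpropanoate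
Product: 5 2-[2-(benzyloxy)-4-bromo-6-(hydroxymethyl)phenoxy]-2-methylpropan-1-ol
Conditions: LiAlH4, THF, 0 °C; H2O
Reagents that add atoms: none
Why: Hydride reduction takes ester and aldehyde to the same CH2OH level, which masks both future formyl groups against the organometallic steps 4 and 6, while the aryl bromide and the benzyl ether are inert at 0 °C.

Step 4
Reactants: 5 2-[2-(benzyloxy)-4-bromo-6-(hydroxymethyl)phenoxy]-2-methylpropan-1-ol
Product: 6 {3-(benzyloxy)-5-(hydroxymethyl)-4-[(1-hydroxy-2-methylpropan-2-yl)oxy]phenyl}boronic acid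
Conditions: B2(OH)4, Pd(OAc)2 (2 mol %), XPhos (2-dicyclohexylphosphino-2',4',6'-triisopropylbiphenyl, 6 mol %), KOAc, EtOH, 80 °C
Reagents that add atoms: tetrahydroxydiboron, OB(O)B(O)O
Why: Miyaura-type palladium-catalysed borylation with tetrahydroxydiboron delivers the free boronic acid directly and tolerates the two primary alcohols and the benzyl ether.

Step 5
Reactants: 7 7-hydroxy-4H-chromen-4-one
Product: 8 7-(benzyloxy)-4H-chromen-4-one
Conditions: BnBr, K2CO3, acetone, reflux
Reagents that add atoms: benzyl bromide, BrCc1ccccc1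
Why: Williamson etherification of the acidic 7-phenol under conditions too mild to open the pyranone ring; the ether also keeps the chromone from being deactivated as a phenoxide in step 6.

Step 6
Reactants: 6 {3-(benzyloxy)-5-(hydroxymethyl)-4-[(1-hydroxy-2-methylpropan-2-yl)oxy]phenyl}boronic acid; 8 7-(benzyloxy)-4H-chromen-4-one
Product: 9 (2S)-7-(benzyloxy)-2-{3-(benzyloxy)-5-(hydroxymethyl)-4-[(1-hydroxy-2-methylpropan-2-yl)oxy]phenyl}-2,3-dihydro-4H-chromen-4-one
Conditions: [Rh(OH)(cod)]2 (1.5 mol %), (S)-MeO-F12-BIPHEP ((S)-(6,6'-dimethoxybiphenyl-2,2'-diyl)bis[bis(3,4,5-trifluorophenyl)phosphine], 3.3 mol %), toluene/THF/H2O, 25 °C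
Reagents that add atoms: none
Why: Hayashi–Miyaura asymmetric 1,4-addition, known for chromones with electron-poor biaryl diphosphines, in which the aryl-rhodium species adds across C2=C3 on the face left open by the (S)-ligand and sets C2 as S, while the base-free medium at room temperature should spare the product from ring opening and from 1,2-addition.

Step 7
Reactants: 9 (2S)-7-(benzyloxy)-2-{3-(benzyloxy)-5-(hydroxymethyl)-4-[(1-hydroxy-2-methylpropan-2-yl)oxy]phenyl}-2,3-dihydro-4H-chromen-4-one
Product: 10 3-(benzyloxy)-5-[(2S)-7-(benzyloxy)-4-oxo-3,4-dihydro-2H-chromen-2-yl]-2-[(2-methyl-1-oxopropan-2-yl)oxy]benzaldehyde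
Conditions: Dess–Martin periodinane (2.5 equiv), CH2Cl2, 0 to 20 °C
Reagents that add atoms: none
Why: Dess–Martin oxidation of both primary carbinols under non-basic conditions, so C2 is not epimerised by retro-oxa-Michael opening, neither new aldehyde can enolise, and both carbinols should be oxidised before a seven-membered lactol can form.

Step 8
Reactants: 10 3-(benzyloxy)-5-[(2S)-7-(benzyloxy)-4-oxo-3,4-dihydro-2H-chromen-2-yl]-2-[(2-methyl-1-oxopropan-2-yl)oxy]benzaldehyde
Product: 11 (2S)-7-(benzyloxy)-2-[(3R,4S)-8-(benzyloxy)-3,4-dihydroxy-2,2-dimethyl-3,4-dihydro-2H-chromen-6-yl]-2,3-dihydro-4H-chromen-4-one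
Conditions: [trans-N,N'-bis(3,5-di-tert-butylsalicylidene)cyclohexane-1,2-diaminato]TiCl2 (10 mol %, the enantiomer found to give 11), N,N'-di-n-propyl-1,13-dimethoxyquinacridinium tetrafluoroborate (5 mol %), Hantzsch ester (diethyl 2,6-dimethyl-1,4-dihydropyridine-3,5-dicarboxylate, 1.2 equiv), PhCF3, 0.01 M, 595 nm LED, 20 °C
Reagents that add atoms: none
Why: Proposed new method: Trivalent titanium, formed from the chiral (salen)TiCl2 by the photoreduced dye, binds the formyl group at C4' and converts it by inner-sphere electron transfer into a persistent titanoxy benzylic (ketyl) radical, which attacks the carbonyl carbon C3' of the tethered 2-aryloxy-2-methylpropanal while the developing oxygen-centred spin is quenched by a second reducing equivalent and the pyridinium acid from the Hantzsch ester frees the diol and the catalyst. The closest known reaction types are the (salen)titanium-catalysed enantioselective, DL-selective pinacol homocoupling of aryl aldehydes under zinc or photoredox turnover, the trans-selective pinacol cyclisation of dialdehydes by titanocene-type trivalent titanium and the enantioselective titanium-catalysed reductive cyclisation of keto nitriles, so that only the intramolecular aryl/alkyl cross-coupling under chiral control is new. Ring D closes 6-exo-trig (radical at C4', C3'=O exocyclic) through a half-chair. C4' is controlled by the salen ligand, which shields one face of the planar titanium-bound ketyl, and C3' is controlled relative to C4' by the half-chair, in which the bulky titanoxy group and the acceptor oxygen take anti, pseudo-equatorial positions to minimise steric and dipole repulsion, which is the trans (DL-type) arrangement and also the more stable diequatorial product should the addition be reversible. The step needs reduction of one carbonyl group out of three and cyclisation faster than dimerisation: the electron-rich ring C ketone and the aliphatic aldehyde lie beyond the reducing power of trivalent titanium (so that the alpha-aryloxy group is not expelled, as it might be by SmI2), the gem-dimethyl C2' removes every enolisable hydrogen and favours closure, the two ortho substituents (8'-benzyloxy and formyl) twist the tertiary ether out of the plane of ring B and hold C3' over the p orbital at C4', and high dilution disfavours homocoupling. C2 is remote and is not touched by the neutral medium.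

Step 9
Reactants: 11 (2S)-7-(benzyloxy)-2-[(3R,4S)-8-(benzyloxy)-3,4-dihydroxy-2,2-dimethyl-3,4-dihydro-2H-chromen-6-yl]-2,3-dihydro-4H-chromen-4-one
Product: 12 (2S)-7-hydroxy-2-[(3R,4S)-3,4,8-trihydroxy-2,2-dimethyl-3,4-dihydro-2H-chromen-6-yl]-2,3-dihydro-4H-chromen-4-one
Conditions: H2 (1 atm), Pd/C, EtOAc, 20 °C, stopped at full conversion
Reagents that add atoms: none
Why: Catalytic hydrogenolysis of the two aryl benzyl ethers, which in neutral ethyl acetate should cleave much faster than the secondary benzylic C4'–OH or the benzylic C2–O1 bond, and which touches no stereocentre and needs neither acid nor base.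

**Compound list**
1 | 5-bromo-2,3-dihydroxybenzaldehyde | O=Cc1cc(Br)cc(O)c1O | starting material
2 | 3-(benzyloxy)-5-bromo-2-hydroxybenzaldehyde | O=Cc1cc(Br)cc(OCc2ccccc2)c1O | intermediate
3 | ethyl 2-bromo-2-methylpropanoate | CCOC(=O)C(C)(C)Br | starting material
4 | ethyl 2-[2-(benzyloxy)-4-bromo-6-formylphenoxy]-2-methylpropanoate | CCOC(=O)C(C)(C)Oc1c(C=O)cc(Br)cc1OCc1ccccc1 | intermediate
5 | 2-[2-(benzyloxy)-4-bromo-6-(hydroxymethyl)phenoxy]-2-methylpropan-1-ol | OCc1cc(Br)cc(OCc2ccccc2)c1OC(C)(C)CO | intermediate
6 | {3-(benzyloxy)-5-(hydroxymethyl)-4-[(1-hydroxy-2-methylpropan-2-yl)oxy]phenyl}boronic acid | OCc1cc(B(O)O)cc(OCc2ccccc2)c1OC(C)(C)CO | intermediate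
7 | 7-hydroxy-4H-chromen-4-one | O=c1ccoc2cc(O)ccc12 | starting material
8 | 7-(benzyloxy)-4H-chromen-4-one | O=c1ccoc2cc(OCc3ccccc3)ccc12 | intermediate
9 | (2S)-7-(benzyloxy)-2-{3-(benzyloxy)-5-(hydroxymethyl)-4-[(1-hydroxy-2-methylpropan-2-yl)oxy]phenyl}-2,3-dihydro-4H-chromen-4-one | OCc1cc([C@@H]2CC(=O)c3ccc(OCc4ccccc4)cc3O2)cc(OCc2ccccc2)c1OC(C)(C)CO | intermediate
10 | 3-(benzyloxy)-5-[(2S)-7-(benzyloxy)-4-oxo-3,4-dihydro-2H-chromen-2-yl]-2-[(2-methyl-1-oxopropan-2-yl)oxy]benzaldehyde | O=Cc1cc([C@@H]2CC(=O)c3ccc(OCc4ccccc4)cc3O2)cc(OCc2ccccc2)c1OC(C)(C)C=O | intermediate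
11 | (2S)-7-(benzyloxy)-2-[(3R,4S)-8-(benzyloxy)-3,4-dihydroxy-2,2-dimethyl-3,4-dihydro-2H-chromen-6-yl]-2,3-dihydro-4H-chromen-4-one | CC1(C)Oc2c(OCc3ccccc3)cc([C@@H]3CC(=O)c4ccc(OCc5ccccc5)cc4O3)cc2[C@H](O)[C@H]1O | intermediate
12 | (2S)-7-hydroxy-2-[(3R,4S)-3,4,8-trihydroxy-2,2-dimethyl-3,4-dihydro-2H-chromen-6-yl]-2,3-dihydro-4H-chromen-4-one | CC1(C)Oc2c(O)cc([C@@H]3CC(=O)c4ccc(O)cc4O3)cc2[C@H](O)[C@H]1O | target

Total step count: 9. Longest linear sequence: 8 steps (1, 2, 3, 4, 6, 7, 8, 9).

**Steps most likely to fail**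

Step 8. Dimerisation of the titanium-bound ketyl between two molecules, or its simple reduction to the benzylic alcohol, may outrun attack on the unactivated aliphatic aldehyde. The facial selectivity of the salen complex is known only for homocoupling and may be poor here. The fallback sets out from 2 and comes back at 11. Ring D is built at the bromide stage as an alkene and oxygenated by established asymmetric catalysis.
- Condensation of 2 with 2-methylprop-1-enylboronic acid and dibenzylamine (catalytic Petasis reaction, then loss of the amine and oxa-6π electrocyclisation; dioxane, 90 °C) should give 8-(benzyloxy)-6-bromo-2,2-dimethyl-2H-chromene F1.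
- Jacobsen–Katsuki epoxidation with [(R,R)-N,N'-bis(3,5-di-tert-butylsalicylidene)cyclohexane-1,2-diaminato]MnCl, NaOCl and 4-phenylpyridine N-oxide in CH2Cl2 at 0 °C is the benchmark reaction for 2,2-dimethylchromenes. It should give (3R,4R)-8-(benzyloxy)-6-bromo-3,4-epoxy-2,2-dimethylchromane F2.
- Dilute aqueous H2SO4 in acetone should open the epoxide at the benzylic C4' with inversion to (3R,4S)-8-(benzyloxy)-6-bromo-2,2-dimethylchromane-3,4-diol F3.
- Borylation under the conditions of step 4 should give [(3R,4S)-8-(benzyloxy)-3,4-dihydroxy-2,2-dimethylchroman-6-yl]boronic acid F4, which is added to 8 under the conditions of step 6 to give 11.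

Step 6. Protodeboronation of the boronic acid may outrun the slow carbometalation of the electron-rich chromone. The fallback sets out from 5 and comes back at 9. It builds ring C by the classical chalcone route and takes the enantiomer by kinetic resolution.
- Bromine–lithium exchange on 5 (n-BuLi, 3.2 equiv, THF, −78 °C) and quenching with DMF should give 3-(benzyloxy)-5-(hydroxymethyl)-4-[(1-hydroxy-2-methylpropan-2-yl)oxy]benzaldehyde F5.
- Claisen–Schmidt condensation with commercial 1-[4-(benzyloxy)-2-hydroxyphenyl]ethanone (KOH, EtOH) should give (E)-1-[4-(benzyloxy)-2-hydroxyphenyl]-3-{3-(benzyloxy)-5-(hydroxymethyl)-4-[(1-hydroxy-2-methylpropan-2-yl)oxy]phenyl}prop-2-en-1-one F6.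
- Oxa-Michael closure (NaOAc, EtOH, reflux, recovered chalcone recycled) should give the racemic form of 9, rac-7-(benzyloxy)-2-{3-(benzyloxy)-5-(hydroxymethyl)-4-[(1-hydroxy-2-methylpropan-2-yl)oxy]phenyl}-2,3-dihydro-4H-chromen-4-one F7.
- Noyori–Ikariya transfer hydrogenation with RuCl[(R,R)-TsDPEN](p-cymene) and HCO2H/Et3N, stopped near half conversion, should consume the matched (2R)-enantiomer. The product is the separable (2R,4R)-7-(benzyloxy)-2-{3-(benzyloxy)-5-(hydroxymethyl)-4-[(1-hydroxy-2-methylpropan-2-yl)oxy]phenyl}-3,4-dihydro-2H-chromen-4-ol F8, and 9 is left behind.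

Step 2. E2 loss of HBr from the tertiary bromide under the action of the hindered phenoxide may outrun substitution. The fallback sets out from 2 and comes back at 5. The tertiary ether is made through a copper-bound propargylic cation equivalent instead of an SN2 reaction.
- Copper-catalysed propargylic etherification of 2 with 2-methylbut-3-yn-2-yl trifluoroacetate (CuCl2 cat., DBU, MeCN, 0 °C) should give 3-(benzyloxy)-5-bromo-2-[(2-methylbut-3-yn-2-yl)oxy]benzaldehyde F9.
- Semihydrogenation (H2, Pd/CaCO3 poisoned with Pb(OAc)2, quinoline, EtOAc) should give 3-(benzyloxy)-5-bromo-2-[(2-methylbut-3-en-2-yl)oxy]benzaldehyde F10.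
- Ozonolysis (O3, CH2Cl2/MeOH, −78 °C) with NaBH4 work-up reduces the ozonide and the aryl aldehyde together and should give 5.

**Further compounds**
F1 | step 8 | 8-(benzyloxy)-6-bromo-2,2-dimethyl-2H-chromene | CC1(C)C=Cc2cc(Br)cc(OCc3ccccc3)c2O1
F2 | step 8 | (3R,4R)-8-(benzyloxy)-6-bromo-3,4-epoxy-2,2-dimethylchromane | CC1(C)Oc2c(OCc3ccccc3)cc(Br)cc2[C@H]2O[C@@H]12
F3 | step 8 | (3R,4S)-8-(benzyloxy)-6-bromo-2,2-dimethylchromane-3,4-diol | CC1(C)Oc2c(OCc3ccccc3)cc(Br)cc2[C@H](O)[C@H]1O
F4 | step 8 | [(3R,4S)-8-(benzyloxy)-3,4-dihydroxy-2,2-dimethylchroman-6-yl]boronic acid | CC1(C)Oc2c(OCc3ccccc3)cc(B(O)O)cc2[C@H](O)[C@H]1O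
F5 | step 6 | 3-(benzyloxy)-5-(hydroxymethyl)-4-[(1-hydroxy-2-methylpropan-2-yl)oxy]benzaldehyde | O=Cc1cc(CO)c(OC(C)(C)CO)c(OCc2ccccc2)c1
F6 | step 6 | (E)-1-[4-(benzyloxy)-2-hydroxyphenyl]-3-{3-(benzyloxy)-5-(hydroxymethyl)-4-[(1-hydroxy-2-methylpropan-2-yl)oxy]phenyl}prop-2-en-1-one | O=C(/C=C/c1cc(CO)c(OC(C)(C)CO)c(OCc2ccccc2)c1)c1ccc(OCc2ccccc2)cc1O
F7 | step 6 | rac-7-(benzyloxy)-2-{3-(benzyloxy)-5-(hydroxymethyl)-4-[(1-hydroxy-2-methylpropan-2-yl)oxy]phenyl}-2,3-dihydro-4H-chromen-4-one | OCc1cc(C2CC(=O)c3ccc(OCc4ccccc4)cc3O2)cc(OCc2ccccc2)c1OC(C)(C)CO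
F8 | step 6 | (2R,4R)-7-(benzyloxy)-2-{3-(benzyloxy)-5-(hydroxymethyl)-4-[(1-hydroxy-2-methylpropan-2-yl)oxy]phenyl}-3,4-dihydro-2H-chromen-4-ol | OCc1cc([C@H]2C[C@@H](O)c3ccc(OCc4ccccc4)cc3O2)cc(OCc2ccccc2)c1OC(C)(C)CO
F9 | step 2 | 3-(benzyloxy)-5-bromo-2-[(2-methylbut-3-yn-2-yl)oxy]benzaldehyde | C#CC(C)(C)Oc1c(C=O)cc(Br)cc1OCc1ccccc1
F10 | step 2 | 3-(benzyloxy)-5-bromo-2-[(2-methylbut-3-en-2-yl)oxy]benzaldehyde | C=CC(C)(C)Oc1c(C=O)cc(Br)cc1OCc1ccccc1
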